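## Retrosynthetic overview

1. Germacrane numbering is used: ten-membered carbocycle C1–C10 (C1/C10 trans-oxirane, CH3 on C10; C3–OH; C4 bears C15 (CHO); ring-cis C4=C5; C8 ester), fused at C6/C7 to the α-methylene-γ-butyrolactone O–C6–C7–C11(=C13)–C12(=O).
2. Endgame: the C15 enal comes from selective oxidation of a primary allylic alcohol; the C8 methacrylate comes from Mitsunobu inversion of the 8-epi alcohol that the ring closure is expected to deliver.
3. Key disconnection C7–C8. The array O–C8–C7–C11(=C13), in which C7 is the β-carbon of the lactone ring and C11=C13 its exo-methylene, is the retron of an SE2′ carbonyl allylation. The carbocycle is therefore opened to an open-chain C8 aldehyde carrying a 3-(bromomethyl)butenolide. One Cr(II) operation closes the ring, sets C7 and C8 and unveils C11=C13; the ring-cis C4=C5 alkene and the trans-oxirane act as turn elements.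
4. Open-chain precursor: butenolide by acrylate ring-closing metathesis at the C6 carbinol; C3–C4 by asymmetric Ni/Cr coupling of a Z-alkenyl iodide (Red-Al/I2 on an enynol from asymmetric alkynylation of acrolein) with an epoxy aldehyde (carboalumination/oxirane opening, Shi epoxidation).
5. Order of ring formation: oxirane (step 3), butenolide (step 12), ten-membered carbocycle (step 15, last).

Key step: step 15

Assumption: in the two ligand-controlled additions (steps 5 and 8) the ligand antipode is the one that gives the stated configuration; both antipodes of each ligand are accessible.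

## Route

Step 1
Reactants: 1 but-3-yn-1-ol
Product: 2 1-[(but-3-yn-1-yloxy)methyl]-4-methoxybenzene
Conditions: NaH, PMBCl, Bu4NI (cat.), THF/DMF, 0 °C to rt
Reagents that add atoms: 4-methoxybenzyl chloride, COc1ccc(CCl)cc1
Why: Williamson etherification, in which NaH deprotonates only the hydroxyl (not the alkyne C–H) and the alkoxide displaces the benzylic chloride; no stereocentre is involved.

Step 2
Reactants: 2 1-[(but-3-yn-1-yloxy)methyl]-4-methoxybenzene; 3 ethylene oxide
Product: 6 (E)-6-[(4-methoxybenzyl)oxy]-4-methylhex-3-en-1-ol, via alkenyldimethylalane 4 (not isolated), via lithium alkenylalanate 5 (not isolated)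
Conditions: Me3Al, Cp2ZrCl2 (cat.), CH2Cl2, 0 °C to rt; excess Me3Al removed; n-BuLi, hexane/THF, −78 °C; then 3, −78 to 0 °C
Reagents that add atoms: trimethylaluminium, C[Al](C)C
Why: Negishi Zr-catalysed syn-carboalumination puts CH3 on the internal and Al on the terminal alkyne carbon, and the derived alanate opens ethylene oxide with retention at the sp2 carbon, so the E-trisubstituted alkene (C1=C10 with C14) should form as one isomer.

Step 3
Reactants: 6 (E)-6-[(4-methoxybenzyl)oxy]-4-methylhex-3-en-1-ol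
Product: 7 2-[(2R,3R)-3-{2-[(4-methoxybenzyl)oxy]ethyl}-3-methyloxiran-2-yl]ethan-1-ol
Conditions: D-fructose-derived Shi ketone (0.3 equiv), Oxone, K2CO3, Bu4NHSO4, MeCN/DMM/aqueous borate buffer (pH 10.5), 0 °C
Reagents that add atoms: potassium peroxymonosulfate (Oxone), [K+].[O-]S(=O)(=O)OO
Why: Shi asymmetric epoxidation, in which the dioxirane of the D-fructose-derived ketone delivers (R,R)-epoxides from trans and trisubstituted alkenes through the spiro transition state, should set C1 and C10 under reagent control, the trans relationship following from the E alkene and the basic buffer preventing cyclisation of the epoxy alcohol.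

Step 4
Reactants: 7 2-[(2R,3R)-3-{2-[(4-methoxybenzyl)oxy]ethyl}-3-methyloxiran-2-yl]ethan-1-ol
Product: 8 2-[(2R,3R)-3-{2-[(4-methoxybenzyl)oxy]ethyl}-3-methyloxiran-2-yl]acetaldehyde
Conditions: Dess–Martin periodinane, NaHCO3, CH2Cl2, 0 °C; used crude at once
Reagents that add atoms: none
Why: Buffered Dess–Martin oxidation should give the β,γ-epoxy aldehyde without touching the oxirane, and immediate use avoids the base- or silica-induced β-elimination typical of such aldehydes.

Step 5
Reactants: 9 tert-butyldimethyl(prop-2-yn-1-yloxy)silane; 10 acrolein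
Product: 12 (3S)-6-[(tert-butyldimethylsilyl)oxy]hex-1-en-4-yn-3-ol, via methyl(alkynyl)zinc 11 (not isolated)
Conditions: Me2Zn, ProPhenol (10 mol%), Ph3P=O (20 mol%), toluene, 0 °C, slow addition of 10
Reagents that add atoms: none
Why: Zn–ProPhenol-catalysed asymmetric alkynylation of an enal, in which the alkynylzinc adds 1,2 to acrolein inside the dinuclear zinc pocket on the Re face, should set the carbinol that becomes C6.

Step 6
Reactants: 12 (3S)-6-[(tert-butyldimethylsilyl)oxy]hex-1-en-4-yn-3-ol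
Product: 14 (3S,4Z)-6-[(tert-butyldimethylsilyl)oxy]-5-iodohexa-1,4-dien-3-ol, via cyclic vinylalanate 13 (not isolated)
Conditions: Red-Al, THF, 0 °C to rt; EtOAc; then I2, −78 to 0 °C
Reagents that add atoms: iodine, II
Why: Hydroxyl-directed trans-hydroalumination delivers hydride to the alkyne carbon next to the carbinol and aluminium to the distal carbon within a five-membered alkoxyaluminate, and iodinolysis with retention should give the Z-iodoalkene (I cis to the carbinol carbon), which is the ring-cis C4=C5 geometry of the target.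

Step 7
Reactants: 14 (3S,4Z)-6-[(tert-butyldimethylsilyl)oxy]-5-iodohexa-1,4-dien-3-ol
Product: 15 tert-butyl{[(2Z,4S)-2-iodo-4-[(triethylsilyl)oxy]hexa-2,5-dien-1-yl]oxy}dimethylsilane
Conditions: TESCl, imidazole, CH2Cl2, 0 °C
Reagents that add atoms: chlorotriethylsilane, CC[Si](Cl)(CC)CC
Why: Standard silylation of the only free hydroxyl, with triethylsilyl chosen because it can later be removed in the presence of tert-butyldimethylsilyl ethers.

Step 8
Reactants: 15 tert-butyl{[(2Z,4S)-2-iodo-4-[(triethylsilyl)oxy]hexa-2,5-dien-1-yl]oxy}dimethylsilane; 8 2-[(2R,3R)-3-{2-[(4-methoxybenzyl)oxy]ethyl}-3-methyloxiran-2-yl]acetaldehyde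
Product: 17 (3S,4Z,6S)-5-{[(tert-butyldimethylsilyl)oxy]methyl}-7-[(2R,3R)-3-{2-[(4-methoxybenzyl)oxy]ethyl}-3-methyloxiran-2-yl]-3-[(triethylsilyl)oxy]hepta-1,4-dien-6-ol, via alkenylchromium(III) dichloride 16 (not isolated)
Conditions: CrCl2, chiral oxazoline–sulfonamide ligand, Et3N, NiCl2 (cat.), THF, rt
Reagents that add atoms: none
Why: Asymmetric Nozaki–Hiyama–Kishi coupling, in which Ni-catalysed activation and transmetalation give the alkenylchromium with retention of alkene geometry and the chiral sulfonamide ligand directs addition to the Re face of the aldehyde, should form the C3–C4 bond and set the (S)-carbinol at C3 under neutral conditions that spare the oxirane.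

Step 9
Reactants: 17 the (3S,4Z,6S)-hepta-1,4-dien-6-ol from step 8
Product: 18 (3S,4Z,6S)-6-[(tert-butyldimethylsilyl)oxy]-5-{[(tert-butyldimethylsilyl)oxy]methyl}-7-[(2R,3R)-3-{2-[(4-methoxybenzyl)oxy]ethyl}-3-methyloxiran-2-yl]-3-[(triethylsilyl)oxy]hepta-1,4-diene
Conditions: TBSCl, imidazole, DMAP (cat.), DMF, rt
Reagents that add atoms: tert-butyldimethylsilyl chloride, CC(C)(C)[Si](C)(C)Cl
Why: Silyl ether formation at the only free hydroxyl under conditions free of Lewis acid, which leave the oxirane intact.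

Step 10
Reactants: 18 the bis-TBS triethylsilyl ether from step 9
Product: 19 (3S,4Z,6S)-6-[(tert-butyldimethylsilyl)oxy]-5-{[(tert-butyldimethylsilyl)oxy]methyl}-7-[(2R,3R)-3-{2-[(4-methoxybenzyl)oxy]ethyl}-3-methyloxiran-2-yl]hepta-1,4-dien-3-ol
Conditions: PPTS (0.2 equiv), MeOH/CH2Cl2 (1:4), 0 °C
Reagents that add atoms: none
Why: Acid-catalysed methanolysis of silyl ethers is governed by size at silicon, so the triethylsilyl ether should be cleaved much faster than the two tert-butyldimethylsilyl ethers, and PPTS at 0 °C is too weak to open the trisubstituted oxirane.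

Step 11
Reactants: 19 the C6 alcohol from step 10; 20 2-(bromomethyl)acrylic acid
Product: 22 (3S,4Z,6S)-6-[(tert-butyldimethylsilyl)oxy]-5-{[(tert-butyldimethylsilyl)oxy]methyl}-7-[(2R,3R)-3-{2-[(4-methoxybenzyl)oxy]ethyl}-3-methyloxiran-2-yl]hepta-1,4-dien-3-yl 2-(bromomethyl)prop-2-enoate, via 2-(bromomethyl)acryloyl chloride 21 (not isolated)
Conditions: 20, (COCl)2, DMF (cat.), CH2Cl2, 0 °C to rt, volatiles removed; then 19, 2,6-lutidine, CH2Cl2, −40 to 0 °C
Reagents that add atoms: none
Why: Acylation of the free C6 hydroxyl by the acid chloride in the presence of a hindered, non-nucleophilic pyridine base that should not displace the allylic bromide, with the C6 configuration untouched.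

Step 12
Reactants: 22 the 2-(bromomethyl)acrylate from step 11
Product: 23 (5R)-3-(bromomethyl)-5-[(1Z,3S)-3-[(tert-butyldimethylsilyl)oxy]-2-{[(tert-butyldimethylsilyl)oxy]methyl}-4-[(2R,3R)-3-{2-[(4-methoxybenzyl)oxy]ethyl}-3-methyloxiran-2-yl]but-1-en-1-yl]furan-2(5H)-one
Conditions: Grubbs II (10 mol%), CH2Cl2 (5 mM), 40 °C
Reagents that add atoms: none
Why: Ring-closing metathesis, in which the Ru carbene loads on the monosubstituted vinyl group and closes onto the 1,1-disubstituted acrylate, should give the five-membered butenolide with loss of ethene, the trisubstituted C4=C5 alkene being inert and the allylic bromide tolerated.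

Step 13
Reactants: 23 the PMB-protected bromomethyl butenolide from step 12
Product: 24 (5R)-3-(bromomethyl)-5-[(1Z,3S)-3-[(tert-butyldimethylsilyl)oxy]-2-{[(tert-butyldimethylsilyl)oxy]methyl}-4-[(2R,3R)-3-(2-hydroxyethyl)-3-methyloxiran-2-yl]but-1-en-1-yl]furan-2(5H)-one
Conditions: DDQ, CH2Cl2/pH 7 phosphate buffer (10:1), 0 °C
Reagents that add atoms: none
Why: Oxidative cleavage of the 4-methoxybenzyl ether by DDQ (benzylic hydride abstraction, then hydrolysis) under buffered conditions should leave silyl ethers, oxirane, butenolide and allylic bromide untouched.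

Step 14
Reactants: 24 the primary alcohol from step 13
Product: 25 (5R)-3-(bromomethyl)-5-[(1Z,3S)-3-[(tert-butyldimethylsilyl)oxy]-2-{[(tert-butyldimethylsilyl)oxy]methyl}-4-[(2R,3R)-3-methyl-3-(2-oxoethyl)oxiran-2-yl]but-1-en-1-yl]furan-2(5H)-one
Conditions: Dess–Martin periodinane, NaHCO3, CH2Cl2, 0 °C; filtered and used crude
Reagents that add atoms: none
Why: Buffered Dess–Martin oxidation should give the C8 β,γ-epoxy aldehyde under non-basic conditions compatible with the allylic bromide, and the crude aldehyde goes straight into the cyclisation.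

Step 15
Reactants: 25 the open-chain C8 aldehyde carrying the 3-(bromomethyl)butenolide
Product: 27 (1R,3S,6R,7R,8S,10R,4Z)-3,15-bis[(tert-butyldimethylsilyl)oxy]-1,10-epoxy-8-hydroxygermacra-4,11(13)-dien-12,6-olide, via allylchromium(III) dichloride 26 (not isolated)
Conditions: CrCl2 (10 equiv), THF, rt, syringe-pump addition of 25 over 12 h (final 1 mM); pH 7 aqueous work-up
Reagents that add atoms: none
Why: Chromium(II) reduces the allylic bromide in two one-electron steps to an allylchromium(III) bound at C13, which adds to the C8 aldehyde through its γ-carbon C7 in a six-membered Zimmerman–Traxler transition state (SE2′), forming the C7–C8 bond and moving the double bond to C11=C13. The closest known reactions are the Nozaki–Hiyama/Barbier allylation of aldehydes with 2-(alkoxycarbonyl)allyl bromides and 3-(bromomethyl)butenolides and its intramolecular use to close ten-membered germacranolide rings. The ten-membered carbocycle closes as a 10-exo-trig addition to the carbonyl, and it is the only ring formed in the step. C7 is controlled by C6: allylic 1,3-strain across the ring-cis C4=C5 alkene holds H6 in the alkene plane and places the C3–C2–C1–C10–C9 tether on the butenolide face opposite to C5, so C8 is delivered anti to the C5 substituent (trans-fused lactone, 7R). C8 is controlled by the chair transition state of the E-locked cyclic allyl unit with C9 equatorial, which should give the anti (7R,8S) alcohol, the 8-epimer that step 16 inverts. The step needs γ- over α-attack (secured by the closed transition state with chromium on the primary C13), ring closure over oligomerisation (high dilution, Z-alkene and trans-oxirane as turn elements) and survival of the β,γ-epoxy aldehyde (neutral, non-basic Cr(II)/THF, aldehyde consumed as it is added).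

Step 16
Reactants: 27 the (7R,8S)-macrocyclic alcohol; 28 methacrylic acid
Product: 29 (1R,3S,6R,7R,8R,10R,4Z)-3,15-bis[(tert-butyldimethylsilyl)oxy]-1,10-epoxy-8-(methacryloyloxy)germacra-4,11(13)-dien-12,6-olide
Conditions: PPh3, DIAD (betaine preformed at 0 °C), 28, BHT (cat.), toluene, 0 °C to rt
Reagents that add atoms: none
Why: Mitsunobu esterification, in which the alcohol is activated as an alkoxyphosphonium ion and displaced by methacrylate in an SN2 step, should invert C8 to the 8R configuration of the target and install the ester in the same operation, with the preformed betaine keeping free phosphine away from the α-methylene lactone.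

Step 17
Reactants: 29 the bis-silylated methacrylate
Product: 30 (1R,3S,6R,7R,8R,10R,4Z)-1,10-epoxy-3,15-dihydroxy-8-(methacryloyloxy)germacra-4,11(13)-dien-12,6-olide
Conditions: TBAF/AcOH (1:1), THF, 0 °C to rt
Reagents that add atoms: none
Why: Fluoride-induced cleavage of both silyl ethers under acetic acid buffering should avoid base-induced translactonisation, acyl migration and conjugate addition as well as acid-induced oxirane opening.

Step 18
Reactants: 30 the C3,C15-diol
Product: 31 (1R,3S,6R,7R,8R,10R,4E)-1,10-epoxy-3-hydroxy-8-(methacryloyloxy)-15-oxogermacra-4,11(13)-dien-12,6-olide (target)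
Conditions: TEMPO (0.2 equiv), PhI(OAc)2 (1.2 equiv), CH2Cl2, rt
Reagents that add atoms: none
Why: Oxoammonium (TEMPO/PhI(OAc)2) oxidation is selective for the primary allylic alcohol over the secondary C3 carbinol and stops at the aldehyde, and the alkene keeps its geometry because CHO cis to H5 is the thermodynamically preferred 2-alkyl-2-enal arrangement.

## Compound list

1 | but-3-yn-1-ol | C#CCCO | starting material
2 | 1-[(but-3-yn-1-yloxy)methyl]-4-methoxybenzene | C#CCCOCc1ccc(OC)cc1 | intermediate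
3 | ethylene oxide | C1CO1 | starting material
4 | (E)-{4-[(4-methoxybenzyl)oxy]-2-methylbut-1-en-1-yl}dimethylalane | C[Al](C)/C=C(\C)CCOCc1ccc(OC)cc1 | intermediate
5 | lithium butyl{(E)-4-[(4-methoxybenzyl)oxy]-2-methylbut-1-en-1-yl}dimethylalanate | [Li+].CCCC[Al-](C)(C)/C=C(\C)CCOCc1ccc(OC)cc1 | intermediate
6 | (E)-6-[(4-methoxybenzyl)oxy]-4-methylhex-3-en-1-ol | OCC/C=C(\C)CCOCc1ccc(OC)cc1 | intermediate
7 | 2-[(2R,3R)-3-{2-[(4-methoxybenzyl)oxy]ethyl}-3-methyloxiran-2-yl]ethan-1-ol | OCC[C@H]1O[C@]1(C)CCOCc1ccc(OC)cc1 | intermediate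
8 | 2-[(2R,3R)-3-{2-[(4-methoxybenzyl)oxy]ethyl}-3-methyloxiran-2-yl]acetaldehyde | O=CC[C@H]1O[C@]1(C)CCOCc1ccc(OC)cc1 | intermediate
9 | tert-butyldimethyl(prop-2-yn-1-yloxy)silane | C#CCO[Si](C)(C)C(C)(C)C | starting material
10 | acrolein | C=CC=O | starting material
11 | {3-[(tert-butyldimethylsilyl)oxy]prop-1-yn-1-yl}(methyl)zinc | C[Zn]C#CCO[Si](C)(C)C(C)(C)C | intermediate
12 | (3S)-6-[(tert-butyldimethylsilyl)oxy]hex-1-en-4-yn-3-ol | C=C[C@H](O)C#CCO[Si](C)(C)C(C)(C)C | intermediate
13 | sodium (5S)-3-{[(tert-butyldimethylsilyl)oxy]methyl}-5-ethenyl-2,2-bis(2-methoxyethoxy)-2,5-dihydro-1,2-oxaaluminol-2-uide (cyclic alkoxy vinylalanate) | [Na+].COCCO[Al-]1(OCCOC)O[C@@H](C=C)C=C1CO[Si](C)(C)C(C)(C)C | intermediate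
14 | (3S,4Z)-6-[(tert-butyldimethylsilyl)oxy]-5-iodohexa-1,4-dien-3-ol | C=C[C@H](O)/C=C(\I)CO[Si](C)(C)C(C)(C)C | intermediate
15 | tert-butyl{[(2Z,4S)-2-iodo-4-[(triethylsilyl)oxy]hexa-2,5-dien-1-yl]oxy}dimethylsilane | C=C[C@H](O[Si](CC)(CC)CC)/C=C(\I)CO[Si](C)(C)C(C)(C)C | intermediate
16 | dichloro{(2Z,4S)-1-[(tert-butyldimethylsilyl)oxy]-4-[(triethylsilyl)oxy]hexa-2,5-dien-2-yl}chromium(III) (ligand omitted) | Cl[Cr](Cl)/C(CO[Si](C)(C)C(C)(C)C)=C\[C@@H](O[Si](CC)(CC)CC)C=C | intermediate
17 | (3S,4Z,6S)-5-{[(tert-butyldimethylsilyl)oxy]methyl}-7-[(2R,3R)-3-{2-[(4-methoxybenzyl)oxy]ethyl}-3-methyloxiran-2-yl]-3-[(triethylsilyl)oxy]hepta-1,4-dien-6-ol | COc1ccc(COCC[C@@]2(C)O[C@@H]2C[C@H](O)/C(CO[Si](C)(C)C(C)(C)C)=C\[C@@H](O[Si](CC)(CC)CC)C=C)cc1 | intermediate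
18 | (3S,4Z,6S)-6-[(tert-butyldimethylsilyl)oxy]-5-{[(tert-butyldimethylsilyl)oxy]methyl}-7-[(2R,3R)-3-{2-[(4-methoxybenzyl)oxy]ethyl}-3-methyloxiran-2-yl]-3-[(triethylsilyl)oxy]hepta-1,4-diene | COc1ccc(COCC[C@@]2(C)O[C@@H]2C[C@H](O[Si](C)(C)C(C)(C)C)/C(CO[Si](C)(C)C(C)(C)C)=C\[C@@H](O[Si](CC)(CC)CC)C=C)cc1 | intermediate
19 | (3S,4Z,6S)-6-[(tert-butyldimethylsilyl)oxy]-5-{[(tert-butyldimethylsilyl)oxy]methyl}-7-[(2R,3R)-3-{2-[(4-methoxybenzyl)oxy]ethyl}-3-methyloxiran-2-yl]hepta-1,4-dien-3-ol | COc1ccc(COCC[C@@]2(C)O[C@@H]2C[C@H](O[Si](C)(C)C(C)(C)C)/C(CO[Si](C)(C)C(C)(C)C)=C\[C@@H](O)C=C)cc1 | intermediate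
20 | 2-(bromomethyl)acrylic acid | C=C(CBr)C(=O)O | starting material
21 | 2-(bromomethyl)acryloyl chloride | C=C(CBr)C(Cl)=O | intermediate
22 | (3S,4Z,6S)-6-[(tert-butyldimethylsilyl)oxy]-5-{[(tert-butyldimethylsilyl)oxy]methyl}-7-[(2R,3R)-3-{2-[(4-methoxybenzyl)oxy]ethyl}-3-methyloxiran-2-yl]hepta-1,4-dien-3-yl 2-(bromomethyl)prop-2-enoate | COc1ccc(COCC[C@@]2(C)O[C@@H]2C[C@H](O[Si](C)(C)C(C)(C)C)/C(CO[Si](C)(C)C(C)(C)C)=C\[C@@H](OC(=O)C(=C)CBr)C=C)cc1 | intermediate
23 | (5R)-3-(bromomethyl)-5-[(1Z,3S)-3-[(tert-butyldimethylsilyl)oxy]-2-{[(tert-butyldimethylsilyl)oxy]methyl}-4-[(2R,3R)-3-{2-[(4-methoxybenzyl)oxy]ethyl}-3-methyloxiran-2-yl]but-1-en-1-yl]furan-2(5H)-one | COc1ccc(COCC[C@@]2(C)O[C@@H]2C[C@H](O[Si](C)(C)C(C)(C)C)/C(CO[Si](C)(C)C(C)(C)C)=C\[C@H]2OC(=O)C(CBr)=C2)cc1 | intermediate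
24 | (5R)-3-(bromomethyl)-5-[(1Z,3S)-3-[(tert-butyldimethylsilyl)oxy]-2-{[(tert-butyldimethylsilyl)oxy]methyl}-4-[(2R,3R)-3-(2-hydroxyethyl)-3-methyloxiran-2-yl]but-1-en-1-yl]furan-2(5H)-one | OCC[C@@]1(C)O[C@@H]1C[C@H](O[Si](C)(C)C(C)(C)C)/C(CO[Si](C)(C)C(C)(C)C)=C\[C@H]1OC(=O)C(CBr)=C1 | intermediate
25 | (5R)-3-(bromomethyl)-5-[(1Z,3S)-3-[(tert-butyldimethylsilyl)oxy]-2-{[(tert-butyldimethylsilyl)oxy]methyl}-4-[(2R,3R)-3-methyl-3-(2-oxoethyl)oxiran-2-yl]but-1-en-1-yl]furan-2(5H)-one | O=CC[C@@]1(C)O[C@@H]1C[C@H](O[Si](C)(C)C(C)(C)C)/C(CO[Si](C)(C)C(C)(C)C)=C\[C@H]1OC(=O)C(CBr)=C1 | intermediate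
26 | allylchromium(III) dichloride of 25 (CH2CrCl2 in place of CH2Br on the butenolide) | O=CC[C@@]1(C)O[C@@H]1C[C@H](O[Si](C)(C)C(C)(C)C)/C(CO[Si](C)(C)C(C)(C)C)=C\[C@H]1OC(=O)C(C[Cr](Cl)Cl)=C1 | intermediate
27 | (1R,3S,6R,7R,8S,10R,4Z)-3,15-bis[(tert-butyldimethylsilyl)oxy]-1,10-epoxy-8-hydroxygermacra-4,11(13)-dien-12,6-olide | O[C@H]1C[C@@]2(C)O[C@@H]2C[C@H](O[Si](C)(C)C(C)(C)C)/C(CO[Si](C)(C)C(C)(C)C)=C\[C@H]2OC(=O)C(=C)[C@@H]21 | intermediate
28 | methacrylic acid | C=C(C)C(=O)O | starting material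
29 | (1R,3S,6R,7R,8R,10R,4Z)-3,15-bis[(tert-butyldimethylsilyl)oxy]-1,10-epoxy-8-(methacryloyloxy)germacra-4,11(13)-dien-12,6-olide | C=C(C)C(=O)O[C@@H]1C[C@@]2(C)O[C@@H]2C[C@H](O[Si](C)(C)C(C)(C)C)/C(CO[Si](C)(C)C(C)(C)C)=C\[C@H]2OC(=O)C(=C)[C@@H]21 | intermediate
30 | (1R,3S,6R,7R,8R,10R,4Z)-1,10-epoxy-3,15-dihydroxy-8-(methacryloyloxy)germacra-4,11(13)-dien-12,6-olide | C=C(C)C(=O)O[C@@H]1C[C@@]2(C)O[C@@H]2C[C@H](O)/C(CO)=C\[C@H]2OC(=O)C(=C)[C@@H]21 | intermediate
31 | (1R,3S,6R,7R,8R,10R,4E)-1,10-epoxy-3-hydroxy-8-(methacryloyloxy)-15-oxogermacra-4,11(13)-dien-12,6-olide | C=C(C)C(=O)O[C@@H]1C[C@@]2(C)O[C@@H]2C[C@H](O)/C(C=O)=C\[C@H]2OC(=O)C(=C)[C@@H]21 | target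

## Step count and risks

Total step count: 18. Longest linear sequence: 15 steps (steps 1–4, then 8–18).

The three steps most likely to fail:

Step 15 (ring closure). What may go wrong: intermolecular coupling in place of ring closure; Cr(III)-promoted opening or β-elimination of the β,γ-epoxy aldehyde before it is trapped; attack on the wrong face at C7 (cis-fused lactone); translactonisation of the chromium alkoxide onto the lactone carbonyl. The fallback replaces the reductive Barbier reaction by a metal-salt-free intramolecular allylboration. It sets out from 24. Pd(0)-catalysed borylation of the allylic bromide with bis(pinacolato)diboron should give the primary allylboronate, the allylboronate alcohol F1. Buffered Dess–Martin oxidation gives the allylboronate aldehyde F2, which on warming in dilute toluene should close the same C7–C8 bond through the same chair transition state to the cyclic borate ester F3. Mild hydrolysis (triethanolamine or aqueous NaHCO3) comes back to the route at 27.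

Step 16 (Mitsunobu inversion). What may go wrong: slow SN2 displacement at the hindered ring carbinol, so that E2 loss of the activated oxygen towards C7 or C9 competes; conjugate addition of free phosphine to the α-methylene lactone. The fallback uses sulfonate displacement instead of redox condensation. It sets out from 27. Chloromethanesulfonyl chloride and pyridine give, with retention, the 8-O-chloromethanesulfonate F4, which is displaced with inversion by caesium methacrylate/18-crown-6 in toluene and comes back to the route at 29.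

Step 8 (asymmetric Ni/Cr coupling). What may go wrong: insufficient facial control by the ligand at C3; opening of the oxirane by the C3 chromium alkoxide (attack at the tertiary carbon); β-elimination of the epoxy aldehyde. The fallback sets the stereocentre by reduction instead of addition. It sets out from 8 and 15, which are coupled under achiral NiCl2/CrCl2 conditions in DMSO to give 17 together with its C3 epimer, the (3R)-alcohol F5. The mixture is oxidised with buffered Dess–Martin periodinane to the enone F6, and (R)-Me-CBS/catecholborane reduction at −78 °C (alkenyl as the large group) comes back to the route at 17 as the (3S)-alcohol.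

Further compounds
F1 | step 15 | (5R)-5-[(1Z,3S)-3-[(tert-butyldimethylsilyl)oxy]-2-{[(tert-butyldimethylsilyl)oxy]methyl}-4-[(2R,3R)-3-(2-hydroxyethyl)-3-methyloxiran-2-yl]but-1-en-1-yl]-3-[(4,4,5,5-tetramethyl-1,3,2-dioxaborolan-2-yl)methyl]furan-2(5H)-one | OCC[C@@]1(C)O[C@@H]1C[C@H](O[Si](C)(C)C(C)(C)C)/C(CO[Si](C)(C)C(C)(C)C)=C\[C@H]1OC(=O)C(CB2OC(C)(C)C(C)(C)O2)=C1
F2 | step 15 | (5R)-5-[(1Z,3S)-3-[(tert-butyldimethylsilyl)oxy]-2-{[(tert-butyldimethylsilyl)oxy]methyl}-4-[(2R,3R)-3-methyl-3-(2-oxoethyl)oxiran-2-yl]but-1-en-1-yl]-3-[(4,4,5,5-tetramethyl-1,3,2-dioxaborolan-2-yl)methyl]furan-2(5H)-one | O=CC[C@@]1(C)O[C@@H]1C[C@H](O[Si](C)(C)C(C)(C)C)/C(CO[Si](C)(C)C(C)(C)C)=C\[C@H]1OC(=O)C(CB2OC(C)(C)C(C)(C)O2)=C1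
F3 | step 15 | 8-O-(4,4,5,5-tetramethyl-1,3,2-dioxaborolan-2-yl) borate ester of 27 | CC1(C)OB(O[C@H]2C[C@@]3(C)O[C@@H]3C[C@H](O[Si](C)(C)C(C)(C)C)/C(CO[Si](C)(C)C(C)(C)C)=C\[C@H]3OC(=O)C(=C)[C@@H]32)OC1(C)C
F4 | step 16 | 8-O-chloromethanesulfonate of 27 (8S) | ClCS(=O)(=O)O[C@H]1C[C@@]2(C)O[C@@H]2C[C@H](O[Si](C)(C)C(C)(C)C)/C(CO[Si](C)(C)C(C)(C)C)=C\[C@H]2OC(=O)C(=C)[C@@H]21
F5 | step 8 | C3 epimer of 17, (3S,4Z,6R)-hepta-1,4-dien-6-ol | COc1ccc(COCC[C@@]2(C)O[C@@H]2C[C@@H](O)/C(CO[Si](C)(C)C(C)(C)C)=C\[C@@H](O[Si](CC)(CC)CC)C=C)cc1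
F6 | step 8 | (3S,4Z)-5-{[(tert-butyldimethylsilyl)oxy]methyl}-7-[(2R,3R)-3-{2-[(4-methoxybenzyl)oxy]ethyl}-3-methyloxiran-2-yl]-3-[(triethylsilyl)oxy]hepta-1,4-dien-6-one | COc1ccc(COCC[C@@]2(C)O[C@@H]2CC(=O)/C(CO[Si](C)(C)C(C)(C)C)=C\[C@@H](O[Si](CC)(CC)CC)C=C)cc1
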